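The readings stem from a simulated flask with made-up constants; the scatter is artificial.

If J were what stopped these flasks, equal charges of J would give equal E. Grey and red both take 19 mM of J, yet grey ends near 2.56 mM, while red's five readings average 12.6 % of its L, or 8.79 mM, which is more. What falls as L rises is the yield, so I reckon the yield against the charge of L.

| flask | L | J | remark | time |
|---|---|---|---|---|
| grey | 5.3 mM | 19 mM | run made earlier |  |
| red | 70 mM | 19 mM | run made earlier |  |
| violet | 20 mM | 20 mM | run made earlier |  |
| delta | 6.0 mM | 12.0 mM |  | 12 h |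
| eta | 80 mM | 60.0 mM |  | 12 h |
| zeta | 20 mM | 12.0 mM |  | 12 h |
| alpha | 80 mM | 30.0 mM |  | 12 h |
| theta | 20 mM | 19.0 mM |  | 12 h |

| run | time / h | E / % |
|---|---|---|
| grey | 0.667 | 26.9 |
| grey | 1.33 | 38.6 |
| grey | 2.50 | 44.7 |
| grey | 4.00 | 47.0 |
| grey | 8.00 | 48.3 |
| red | 0.833 | 12.3 |
| red | 2.00 | 13.2 |
| red | 4.00 | 12.5 |
| red | 6.00 | 11.8 |
| red | 8.00 | 13.0 |
| violet | 0.667 | 20.2 |
| violet | 1.33 | 25.6 |
| violet | 2.50 | 29.9 |
| violet | 4.00 | 30.3 |
| violet | 8.00 | 34.0 |

(readings scatter by 1 percentage point)



- the flasks by amount of E, in percent of the L charged, highest first, at 12 h (delta / eta / zeta / alpha / theta)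
- the same order at 4.0 d (delta / eta / zeta / alpha / theta)
- the amount of E, in percent of the L charged of the flask you put first, at 12 h
- the amount of E, in percent of the L charged of the flask you put last, at 12 h

Both ends can be solved in the head. In a very dilute flask, take the yield y as a constant, a ceiling Y. In a very concentrated one, take E itself as constant, a cap C, so that y = C/[L]. Adding reciprocals joins the ends: 1/y = 1/Y + [L]/C, a straight line in the charged [L]. Through grey and red it gives C = 11.0 mM and Y = 63.0 %. Their quotient C/Y, 17.4 mM, is the charge at which the yield stands at half of Y: the half-yield charge H, with y = Y/(1 + [L]/H). Violet, left out of the line, is the test: the line says 29.3 %, and its last readings are 30.3 % and 34.0 %.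

These runs keep J near 19.0 mM, so they cannot show what J does to H, and I bracket it. In one version H ignores J; in the other H grows in proportion to J. A run spends J, so its charge overstates what stands later, and I expect the flask between the versions and take the midpoint. That gives delta 43.8 %, theta 29.3 %, zeta 25.8 %, eta 18.5 % and alpha 13.7 %. Delta stands highest and alpha lowest. Red stays level after 2.00 h, so I keep this order at 4.0 d.

The forecast, which differs from this reckoning, gave eta > delta > theta > zeta > alpha at 12 h and eta > delta > theta > zeta > alpha at 4.0 d, with 34.7 % (29 % to 40 %) first and 17.6 % (15 % to 21 %) last, in the words “So J is being lost, and E stops when J is gone.”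

The flask gives delta > theta > zeta > eta > alpha at 12 h and delta > theta > zeta > eta > alpha at 4.0 d, with 49.1 % for delta and 15.3 % for alpha. L is the limiting reagent in delta, which ends with 0.48 % of its L and 54 % of its J. Measured in H, delta's charge is 0.344 and alpha's 4.59, and delta stands 5.3 percentage points above my midpoint.

    L + J → E (k = 0.0110 L mol⁻¹ s⁻¹)
    L + 2 J → G (k = 0.530 L² mol⁻² s⁻¹)
    2 L → Z (k = 0.0120 L mol⁻¹ s⁻¹)

Take a further flask like alpha but with 75 mM of J. H gives 11.3 % and 29.1 % for the two versions, so the midpoint is 20.2 %. The computed flask gives 22.1 %.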